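**Assumption:** positions are cited with labdane numbering (C1–C20; C20 is the acetoxymethyl carbon on C10; α = lower face, β = upper face). Commercial (−)-linalool is taken as the (R)-enantiomer, and compounds are numbered in the order of the forward steps.

## Retrosynthetic overview

1. The target comes from its C13 silyl ether, which comes from a 3-ketone by axial-selective hydride delivery; the ketone comes from the 2α-angelate of a bicyclic 2α,3β-diol.
2. The bicyclic diol comes from an acyclic (2R)-allylic alcohol that already carries the C20 acetate and the silylated linalool terminus. Hydroxyl-directed epoxidation of C3=C4 is followed by one cationic cascade that closes ring A (C4–C5) and then ring B (C9–C10) and ends by loss of H-7.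
3. The acyclic alcohol comes from a Z-selective Still–Gennari olefination (C5=C10) of a C12 aldehyde with a Weinreb-amide phosphonate, then isobutenyl Grignard addition and CBS reduction (C2).
4. The C12 aldehyde comes from (R)-linalool (source of C13) by allylic oxidation and two-carbon homologation.

## Route

Step 1
Reactants: 1 (R)-linalool [(3R)-3,7-dimethylocta-1,6-dien-3-ol]
Product: 2 tert-butyl{[(3R)-3,7-dimethylocta-1,6-dien-3-yl]oxy}dimethylsilane
Conditions: TBSOTf, 2,6-lutidine, CH2Cl2, 0 °C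
Reagents that add atoms: tert-butyldimethylsilyl trifluoromethanesulfonate, CC(C)(C)[Si](C)(C)OS(=O)(=O)C(F)(F)F
Why: Silyl-triflate protection of a tertiary alcohol turns the C13 oxygen into a bulky, poorly nucleophilic ether and leaves the stereocentre taken from (R)-linalool untouched.

Step 2
Reactants: 2 tert-butyl{[(3R)-3,7-dimethylocta-1,6-dien-3-yl]oxy}dimethylsilane
Product: 3 (2E,6R)-6-[(tert-butyldimethylsilyl)oxy]-2,6-dimethylocta-2,7-dien-1-ol
Conditions: SeO2 (0.3 equiv), t-BuOOH, salicylic acid (cat.), CH2Cl2, 0 °C to rt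
Reagents that add atoms: tert-butyl hydroperoxide, CC(C)(C)OO
Why: Riley allylic oxidation (ene reaction, then [2,3]-shift) hydroxylates only the E-methyl group of the trisubstituted alkene, and the vinyl group has no allylic hydrogen.

Step 3
Reactants: 3 (2E,6R)-6-[(tert-butyldimethylsilyl)oxy]-2,6-dimethylocta-2,7-dien-1-ol
Product: 4 tert-butyl{[(3R,6E)-8-bromo-3,7-dimethylocta-1,6-dien-3-yl]oxy}dimethylsilane
Conditions: CBr4, PPh3, CH2Cl2, 0 °C
Reagents that add atoms: carbon tetrabromide, BrC(Br)(Br)Br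
Why: The Appel reaction converts the primary allylic alcohol into the bromide under neutral conditions that preserve the silyl ether and the E geometry.

Step 4
Reactants: 4 tert-butyl{[(3R,6E)-8-bromo-3,7-dimethylocta-1,6-dien-3-yl]oxy}dimethylsilane; 5 N-tert-butylethanimine (acetaldehyde tert-butylimine)
Product: 7 (4E,8R)-8-[(tert-butyldimethylsilyl)oxy]-4,8-dimethyldeca-4,9-dienal, via N-tert-butyl imine of this aldehyde 6 (not isolated)
Conditions: LiN(iPr)2, 5, THF, −78 °C; then 4, −78 to 0 °C; then aq. oxalic acid, rt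
Reagents that add atoms: water, O
Why: Metalated-imine (aza-enolate) alkylation displaces the primary allylic bromide by SN2 (SN2′ is blocked by the fully substituted γ-carbon), and mild aqueous acid then releases the aldehyde, a two-carbon homologation that creates no stereocentre.

Step 5
Reactants: 8 methyl 2-[bis(2,2,2-trifluoroethoxy)phosphoryl]acetate; 9 2-chloro-N-methoxy-N-methylacetamide
Product: 10 methyl 2-[bis(2,2,2-trifluoroethoxy)phosphoryl]-4-[methoxy(methyl)amino]-4-oxobutanoate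
Conditions: NaH, NaI (cat.), THF/DMF, 0 °C to rt
Reagents that add atoms: none
Why: C-alkylation (SN2, iodide catalysis) of the stabilised phosphonoacetate anion with the α-chloro amide attaches the future C1–C2 unit as a Weinreb amide.

Step 6
Reactants: 7 (4E,8R)-8-[(tert-butyldimethylsilyl)oxy]-4,8-dimethyldeca-4,9-dienal; 10 methyl 2-[bis(2,2,2-trifluoroethoxy)phosphoryl]-4-[methoxy(methyl)amino]-4-oxobutanoate
Product: 11 methyl (2Z,6E,10R)-10-[(tert-butyldimethylsilyl)oxy]-2-{2-[methoxy(methyl)amino]-2-oxoethyl}-6,10-dimethyldodeca-2,6,11-trienoate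
Conditions: KN(SiMe3)2, 18-crown-6, THF, −78 °C
Reagents that add atoms: none
Why: In this Still–Gennari olefination the bis(trifluoroethyl) phosphonate under dissociating conditions eliminates from the kinetic adduct to give the Z-trisubstituted enoate (ester carbon C20 cis to C6), the C5=C10 geometry needed for a trans ring fusion.

Step 7
Reactants: 11 methyl (2Z,6E,10R)-10-[(tert-butyldimethylsilyl)oxy]-2-{2-[methoxy(methyl)amino]-2-oxoethyl}-6,10-dimethyldodeca-2,6,11-trienoate; 12 2-methylprop-1-enylmagnesium bromide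
Product: 13 methyl (2Z,6E,10R)-10-[(tert-butyldimethylsilyl)oxy]-6,10-dimethyl-2-(4-methyl-2-oxopent-3-en-1-yl)dodeca-2,6,11-trienoate
Conditions: THF, −30 to 0 °C; aq. NH4Cl
Reagents that add atoms: none
Why: In this Weinreb ketone synthesis the alkenyl Grignard adds once to the N-methoxy-N-methylamide through a stable magnesium chelate, faster than to the hindered α-branched enoate, and the enone appears only on quench.

Step 8
Reactants: 13 methyl (2Z,6E,10R)-10-[(tert-butyldimethylsilyl)oxy]-6,10-dimethyl-2-(4-methyl-2-oxopent-3-en-1-yl)dodeca-2,6,11-trienoate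
Product: 14 methyl (2Z,6E,10R)-10-[(tert-butyldimethylsilyl)oxy]-2-[(2R)-2-hydroxy-4-methylpent-3-en-1-yl]-6,10-dimethyldodeca-2,6,11-trienoate
Conditions: (S)-2-methyl-CBS-oxazaborolidine [(3aS)-1-methyl-3,3-diphenyltetrahydro-1H,3H-pyrrolo[1,2-c][1,3,2]oxazaborole] (20 mol %), catecholborane, toluene, −78 °C
Reagents that add atoms: none
Why: In this Corey–Bakshi–Shibata reduction the (S)-oxazaborolidine delivers hydride to the enone carbonyl with the alkenyl group as the large substituent, setting the (R)-carbinol at C2 without touching the ester or the alkenes.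

Step 9
Reactants: 14 methyl (2Z,6E,10R)-10-[(tert-butyldimethylsilyl)oxy]-2-[(2R)-2-hydroxy-4-methylpent-3-en-1-yl]-6,10-dimethyldodeca-2,6,11-trienoate
Product: 15 (2Z,6E,10R)-10-[(tert-butyldimethylsilyl)oxy]-2-[(2R)-2-hydroxy-4-methylpent-3-en-1-yl]-6,10-dimethyldodeca-2,6,11-trien-1-ol
Conditions: iBu2AlH (4 equiv), CH2Cl2, −78 to 0 °C; aq. potassium sodium tartrate
Reagents that add atoms: none
Why: Hydride reduction of the conjugated methyl ester by iBu2AlH gives the primary allylic alcohol (C20–OH) with the Z geometry retained.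

Step 10
Reactants: 15 (2Z,6E,10R)-10-[(tert-butyldimethylsilyl)oxy]-2-[(2R)-2-hydroxy-4-methylpent-3-en-1-yl]-6,10-dimethyldodeca-2,6,11-trien-1-ol
Product: 16 [(2Z,6E,10R)-10-[(tert-butyldimethylsilyl)oxy]-2-[(2R)-2-hydroxy-4-methylpent-3-en-1-yl]-6,10-dimethyldodeca-2,6,11-trien-1-yl] acetate
Conditions: AcCl (1.05 equiv), 2,4,6-collidine, CH2Cl2, −78 °C
Reagents that add atoms: acetyl chloride, CC(Cl)=O
Why: Kinetically controlled acylation esterifies the unhindered primary allylic hydroxyl in preference to the secondary one and so installs the C20 acetate of the target.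

Step 11
Reactants: 16 [(2Z,6E,10R)-10-[(tert-butyldimethylsilyl)oxy]-2-[(2R)-2-hydroxy-4-methylpent-3-en-1-yl]-6,10-dimethyldodeca-2,6,11-trien-1-yl] acetate
Product: 18 (13R)-13-[(tert-butyldimethylsilyl)oxy]-2α,3β-dihydroxylabda-7,14-dien-20-yl acetate, via threo epoxy alcohol 17 (not isolated)
Conditions: VO(acac)2 (5 mol %), t-BuOOH (1.1 equiv, in decane), CH2Cl2, 0 °C; then MeAlCl2 (4 equiv), −78 °C; aq. potassium sodium tartrate
Reagents that add atoms: tert-butyl hydroperoxide, CC(C)(C)OO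
Why: Proposed new method: the free C2 hydroxyl first steers the vanadium-catalysed epoxidation to C3=C4 only (threo by the A1,3-strain model, giving the (3S)-epoxide 17) and then, as a chelating dichloroaluminium alkoxide, activates that epoxide for anti opening at C4 by the C5=C10 π bond in a chair–chair fold (C2–O and C3–O equatorial; the Z-C5=C10 and E-C8=C9 geometries translate into 5α-H, 10β-CH2OAc and 9α-H), after which the C8 cation sheds the accessible axial 7α-H to give the trisubstituted Δ7 alkene; the closest known reaction types are the VO(acac)2/t-BuOOH directed epoxidation of allylic alcohols and the MeAlCl2-promoted epoxide-initiated cation–olefin (polyene) bicyclisation, here run in one flask on an epoxy alcohol whose nucleophilic alkene carries an allylic acetate.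

Step 12
Reactants: 18 (13R)-13-[(tert-butyldimethylsilyl)oxy]-2α,3β-dihydroxylabda-7,14-dien-20-yl acetate; 19 angelic acid [(2Z)-2-methylbut-2-enoic acid]
Product: 21 (13R)-20-acetoxy-13-[(tert-butyldimethylsilyl)oxy]-3β-hydroxylabda-7,14-dien-2α-yl (2Z)-2-methylbut-2-enoate, via angelic 2,4,6-trichlorobenzoic anhydride 20 (not isolated)
Conditions: 19, 2,4,6-trichlorobenzoyl chloride, Et3N, toluene, rt; then 18, 80 °C
Reagents that add atoms: none
Why: In this Yamaguchi esterification the mixed anhydride acylates the less hindered equatorial C2 hydroxyl rather than the neopentyl C3 hydroxyl, and the DMAP-free heating protocol avoids Z-to-E isomerisation to the tiglate.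

Step 13
Reactants: 21 (13R)-20-acetoxy-13-[(tert-butyldimethylsilyl)oxy]-3β-hydroxylabda-7,14-dien-2α-yl (2Z)-2-methylbut-2-enoate
Product: 22 (13R)-20-acetoxy-13-[(tert-butyldimethylsilyl)oxy]-3-oxolabda-7,14-dien-2α-yl (2Z)-2-methylbut-2-enoate
Conditions: Dess–Martin periodinane, NaHCO3, CH2Cl2, rt
Reagents that add atoms: none
Why: Dess–Martin oxidation converts the remaining secondary C3 alcohol into the ketone under buffered conditions, and the 2α-acyloxy group is already in the stable equatorial position.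

Step 14
Reactants: 22 (13R)-20-acetoxy-13-[(tert-butyldimethylsilyl)oxy]-3-oxolabda-7,14-dien-2α-yl (2Z)-2-methylbut-2-enoate
Product: 23 (13R)-20-acetoxy-13-[(tert-butyldimethylsilyl)oxy]-3α-hydroxylabda-7,14-dien-2α-yl (2Z)-2-methylbut-2-enoate
Conditions: K[(s-Bu)3BH], THF, −78 °C; AcOH quench at −78 °C
Reagents that add atoms: none
Why: In this bulky trialkylborohydride reduction hydride arrives along the equatorial (β) trajectory, as in reductions of 4,4-dimethyl-3-oxo terpenoids with such reagents, giving the axial 3α-alcohol cis to the 2α-ester, and the cold acidic quench prevents acyl migration.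

Step 15
Reactants: 23 (13R)-20-acetoxy-13-[(tert-butyldimethylsilyl)oxy]-3α-hydroxylabda-7,14-dien-2α-yl (2Z)-2-methylbut-2-enoate
Product: 24 CNP0171655.1 [(13R)-20-acetoxy-3α,13-dihydroxylabda-7,14-dien-2α-yl (2Z)-2-methylbut-2-enoate]
Conditions: HF·pyridine, pyridine, THF, 0 °C to rt
Reagents that add atoms: none
Why: Buffered fluoride desilylation cleaves the tertiary silyl ether without ionising the allylic carbinol or moving the esters and releases the target.

## Compound list

1 | (R)-linalool, (3R)-3,7-dimethylocta-1,6-dien-3-ol | C=C[C@](C)(O)CCC=C(C)C | starting material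
2 | tert-butyl{[(3R)-3,7-dimethylocta-1,6-dien-3-yl]oxy}dimethylsilane | C=C[C@](C)(O[Si](C)(C)C(C)(C)C)CCC=C(C)C | intermediate
3 | (2E,6R)-6-[(tert-butyldimethylsilyl)oxy]-2,6-dimethylocta-2,7-dien-1-ol | C=C[C@](C)(O[Si](C)(C)C(C)(C)C)CC/C=C(\C)CO | intermediate
4 | tert-butyl{[(3R,6E)-8-bromo-3,7-dimethylocta-1,6-dien-3-yl]oxy}dimethylsilane | C=C[C@](C)(O[Si](C)(C)C(C)(C)C)CC/C=C(\C)CBr | intermediate
5 | N-tert-butylethanimine (acetaldehyde tert-butylimine) | CC=NC(C)(C)C | starting material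
6 | N-tert-butyl imine of (4E,8R)-8-[(tert-butyldimethylsilyl)oxy]-4,8-dimethyldeca-4,9-dienal | C=C[C@](C)(O[Si](C)(C)C(C)(C)C)CC/C=C(\C)CCC=NC(C)(C)C | intermediate (not isolated)
7 | (4E,8R)-8-[(tert-butyldimethylsilyl)oxy]-4,8-dimethyldeca-4,9-dienal | C=C[C@](C)(O[Si](C)(C)C(C)(C)C)CC/C=C(\C)CCC=O | intermediate
8 | methyl 2-[bis(2,2,2-trifluoroethoxy)phosphoryl]acetate (Still–Gennari reagent) | COC(=O)CP(=O)(OCC(F)(F)F)OCC(F)(F)F | starting material
9 | 2-chloro-N-methoxy-N-methylacetamide | CON(C)C(=O)CCl | starting material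
10 | methyl 2-[bis(2,2,2-trifluoroethoxy)phosphoryl]-4-[methoxy(methyl)amino]-4-oxobutanoate | COC(=O)C(CC(=O)N(C)OC)P(=O)(OCC(F)(F)F)OCC(F)(F)F | intermediate
11 | methyl (2Z,6E,10R)-10-[(tert-butyldimethylsilyl)oxy]-2-{2-[methoxy(methyl)amino]-2-oxoethyl}-6,10-dimethyldodeca-2,6,11-trienoate | C=C[C@](C)(O[Si](C)(C)C(C)(C)C)CC/C=C(\C)CC/C=C(/CC(=O)N(C)OC)C(=O)OC | intermediate
12 | 2-methylprop-1-enylmagnesium bromide | CC(C)=C[Mg]Br | starting material
13 | methyl (2Z,6E,10R)-10-[(tert-butyldimethylsilyl)oxy]-6,10-dimethyl-2-(4-methyl-2-oxopent-3-en-1-yl)dodeca-2,6,11-trienoate | C=C[C@](C)(O[Si](C)(C)C(C)(C)C)CC/C=C(\C)CC/C=C(/CC(=O)C=C(C)C)C(=O)OC | intermediate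
14 | methyl (2Z,6E,10R)-10-[(tert-butyldimethylsilyl)oxy]-2-[(2R)-2-hydroxy-4-methylpent-3-en-1-yl]-6,10-dimethyldodeca-2,6,11-trienoate | C=C[C@](C)(O[Si](C)(C)C(C)(C)C)CC/C=C(\C)CC/C=C(/C[C@@H](O)C=C(C)C)C(=O)OC | intermediate
15 | (2Z,6E,10R)-10-[(tert-butyldimethylsilyl)oxy]-2-[(2R)-2-hydroxy-4-methylpent-3-en-1-yl]-6,10-dimethyldodeca-2,6,11-trien-1-ol | C=C[C@](C)(O[Si](C)(C)C(C)(C)C)CC/C=C(\C)CC/C=C(/C[C@@H](O)C=C(C)C)CO | intermediate
16 | [(2Z,6E,10R)-10-[(tert-butyldimethylsilyl)oxy]-2-[(2R)-2-hydroxy-4-methylpent-3-en-1-yl]-6,10-dimethyldodeca-2,6,11-trien-1-yl] acetate | C=C[C@](C)(O[Si](C)(C)C(C)(C)C)CC/C=C(\C)CC/C=C(/C[C@@H](O)C=C(C)C)COC(C)=O | intermediate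
17 | [(2Z,6E,10R)-10-[(tert-butyldimethylsilyl)oxy]-2-{(2R)-2-[(2S)-3,3-dimethyloxiran-2-yl]-2-hydroxyethyl}-6,10-dimethyldodeca-2,6,11-trien-1-yl] acetate (threo epoxy alcohol) | C=C[C@](C)(O[Si](C)(C)C(C)(C)C)CC/C=C(\C)CC/C=C(/C[C@@H](O)[C@@H]1OC1(C)C)COC(C)=O | intermediate (not isolated)
18 | (13R)-13-[(tert-butyldimethylsilyl)oxy]-2α,3β-dihydroxylabda-7,14-dien-20-yl acetate (5α-H, 9α-H, 10β-CH2OAc) | C=C[C@](C)(O[Si](C)(C)C(C)(C)C)CC[C@H]1C(C)=CC[C@H]2C(C)(C)[C@@H](O)[C@H](O)C[C@]12COC(C)=O | intermediate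
19 | angelic acid, (2Z)-2-methylbut-2-enoic acid | C/C=C(/C)C(=O)O | starting material
20 | (2Z)-2-methylbut-2-enoic 2,4,6-trichlorobenzoic anhydride | C/C=C(/C)C(=O)OC(=O)c1c(Cl)cc(Cl)cc1Cl | intermediate (not isolated)
21 | (13R)-20-acetoxy-13-[(tert-butyldimethylsilyl)oxy]-3β-hydroxylabda-7,14-dien-2α-yl (2Z)-2-methylbut-2-enoate | C=C[C@](C)(O[Si](C)(C)C(C)(C)C)CC[C@H]1C(C)=CC[C@H]2C(C)(C)[C@@H](O)[C@H](OC(=O)/C(C)=C\C)C[C@]12COC(C)=O | intermediate
22 | (13R)-20-acetoxy-13-[(tert-butyldimethylsilyl)oxy]-3-oxolabda-7,14-dien-2α-yl (2Z)-2-methylbut-2-enoate | C=C[C@](C)(O[Si](C)(C)C(C)(C)C)CC[C@H]1C(C)=CC[C@H]2C(C)(C)C(=O)[C@H](OC(=O)/C(C)=C\C)C[C@]12COC(C)=O | intermediate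
23 | (13R)-20-acetoxy-13-[(tert-butyldimethylsilyl)oxy]-3α-hydroxylabda-7,14-dien-2α-yl (2Z)-2-methylbut-2-enoate | C=C[C@](C)(O[Si](C)(C)C(C)(C)C)CC[C@H]1C(C)=CC[C@H]2C(C)(C)[C@H](O)[C@H](OC(=O)/C(C)=C\C)C[C@]12COC(C)=O | intermediate
24 | CNP0171655.1, (13R)-20-acetoxy-3α,13-dihydroxylabda-7,14-dien-2α-yl (2Z)-2-methylbut-2-enoate | C=C[C@](C)(O)CC[C@H]1C(C)=CC[C@H]2C(C)(C)[C@H](O)[C@H](OC(=O)/C(C)=C\C)C[C@]12COC(C)=O | target

## Step count

- Total steps: 15.
- Longest linear sequence: 14 (steps 1–4 and 6–15, from (R)-linalool).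

## Steps most likely to fail, with fallbacks

**Step 11 (epoxidation–bicyclisation).** Three things can go wrong:
- the C20 acetate carbonyl may trap the C10 cation as an acetoxonium ion before ring B closes;
- the tertiary allylic silyl ether may ionise under MeAlCl2;
- the C8 cation may give Δ8(17) or Δ8 isomers besides Δ7.

The fallback removes the participating ester and stages the sequence; it sets out from diol 15 and comes back at 18. The primary hydroxyl of 15 is silylated (TBDPSCl, imidazole) to the allylic alcohol (4R,6Z,10E,14R)-14-[(tert-butyldimethylsilyl)oxy]-6-{[(tert-butyldiphenylsilyl)oxy]methyl}-2,10,14-trimethylhexadeca-2,6,10,15-tetraen-4-ol F1. Directed epoxidation (VO(acac)2, t-BuOOH) gives the isolated threo epoxy alcohol F2. MeAlCl2 at −78 °C cyclises it to the bicyclic diol 20-silyl ether F3. AcOH-buffered Bu4NF at 0 °C removes only the primary silyl group and gives the 2α,3β,20-triol F4. Its primary hydroxyl is then acetylated (AcCl, 2,4,6-collidine, −78 °C) to rejoin the route at 18.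

**Step 14 (ketone reduction).** The hydride may attack axially and give the 3β-epimer. The α-acyloxy ketone also invites acyl migration or conjugate reduction of the angelate. The fallback changes the order so that reduction is done on an ester-free ring A and the angelate goes on last; it sets out from 18 and comes back at 24. The equatorial C2 hydroxyl of 18 is silylated (Et3SiCl, imidazole, −20 °C) to the 2-O-triethylsilyl ether F5. Dess–Martin oxidation gives the 3-ketone F6. Reduction with Li[(s-Bu)3BH] at −78 °C gives the 3α-alcohol F7. HF·pyridine removes both silyl groups to give the 2α,3α,13-triol 20-acetate F8. Yamaguchi esterification with angelic acid 19 then acylates the equatorial C2 hydroxyl in preference to the axial neopentyl C3 and the tertiary C13 hydroxyls, giving 24.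

**Step 7 (Grignard addition to the Weinreb amide).** The enoate may compete for the Grignard reagent. Enone 13 also has acidic C1 protons, which can move the C5=C10 bond into conjugation. The fallback sets the C2 stereocentre before the olefination; it sets out from phosphonate 10 (with aldehyde 7) and comes back at 15. Phosphonate 10 is treated with 2.2 equiv of Grignard reagent 12; the first equivalent deprotonates the phosphonoacetate and shields its ester. This gives the keto phosphonate methyl 2-[bis(2,2,2-trifluoroethoxy)phosphoryl]-6-methyl-4-oxohept-5-enoate F9. CBS reduction as in step 8 gives the (4R)-hydroxy phosphonate F10, which lactonises on work-up to the phosphono lactone (5R)-3-[bis(2,2,2-trifluoroethoxy)phosphoryl]-5-(2-methylprop-1-en-1-yl)oxolan-2-one F11. Still–Gennari olefination of F11 with aldehyde 7 (KN(SiMe3)2, 18-crown-6) gives the Z-alkylidene lactone F12. Reduction of F12 with iBu2AlH opens the lactone to diol 15.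

## Further compounds

F1 | step 11 | (4R,6Z,10E,14R)-14-[(tert-butyldimethylsilyl)oxy]-6-{[(tert-butyldiphenylsilyl)oxy]methyl}-2,10,14-trimethylhexadeca-2,6,10,15-tetraen-4-ol | C=C[C@](C)(O[Si](C)(C)C(C)(C)C)CC/C=C(\C)CC/C=C(/C[C@@H](O)C=C(C)C)CO[Si](c1ccccc1)(c1ccccc1)C(C)(C)C
F2 | step 11 | (1R,3Z,7E,11R)-11-[(tert-butyldimethylsilyl)oxy]-3-{[(tert-butyldiphenylsilyl)oxy]methyl}-1-[(2S)-3,3-dimethyloxiran-2-yl]-7,11-dimethyltrideca-3,7,12-trien-1-ol | C=C[C@](C)(O[Si](C)(C)C(C)(C)C)CC/C=C(\C)CC/C=C(/C[C@@H](O)[C@@H]1OC1(C)C)CO[Si](c1ccccc1)(c1ccccc1)C(C)(C)C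
F3 | step 11 | (13R)-13-[(tert-butyldimethylsilyl)oxy]-20-[(tert-butyldiphenylsilyl)oxy]labda-7,14-diene-2α,3β-diol | C=C[C@](C)(O[Si](C)(C)C(C)(C)C)CC[C@H]1C(C)=CC[C@H]2C(C)(C)[C@@H](O)[C@H](O)C[C@]12CO[Si](c1ccccc1)(c1ccccc1)C(C)(C)C
F4 | step 11 | (13R)-13-[(tert-butyldimethylsilyl)oxy]labda-7,14-diene-2α,3β,20-triol | C=C[C@](C)(O[Si](C)(C)C(C)(C)C)CC[C@H]1C(C)=CC[C@H]2C(C)(C)[C@@H](O)[C@H](O)C[C@]12CO
F5 | step 14 | (13R)-13-[(tert-butyldimethylsilyl)oxy]-3β-hydroxy-2α-[(triethylsilyl)oxy]labda-7,14-dien-20-yl acetate | C=C[C@](C)(O[Si](C)(C)C(C)(C)C)CC[C@H]1C(C)=CC[C@H]2C(C)(C)[C@@H](O)[C@H](O[Si](CC)(CC)CC)C[C@]12COC(C)=O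
F6 | step 14 | (13R)-13-[(tert-butyldimethylsilyl)oxy]-3-oxo-2α-[(triethylsilyl)oxy]labda-7,14-dien-20-yl acetate | C=C[C@](C)(O[Si](C)(C)C(C)(C)C)CC[C@H]1C(C)=CC[C@H]2C(C)(C)C(=O)[C@H](O[Si](CC)(CC)CC)C[C@]12COC(C)=O
F7 | step 14 | (13R)-13-[(tert-butyldimethylsilyl)oxy]-3α-hydroxy-2α-[(triethylsilyl)oxy]labda-7,14-dien-20-yl acetate | C=C[C@](C)(O[Si](C)(C)C(C)(C)C)CC[C@H]1C(C)=CC[C@H]2C(C)(C)[C@H](O)[C@H](O[Si](CC)(CC)CC)C[C@]12COC(C)=O
F8 | step 14 | (13R)-2α,3α,13-trihydroxylabda-7,14-dien-20-yl acetate | C=C[C@](C)(O)CC[C@H]1C(C)=CC[C@H]2C(C)(C)[C@H](O)[C@H](O)C[C@]12COC(C)=O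
F9 | step 7 | methyl 2-[bis(2,2,2-trifluoroethoxy)phosphoryl]-6-methyl-4-oxohept-5-enoate | COC(=O)C(CC(=O)C=C(C)C)P(=O)(OCC(F)(F)F)OCC(F)(F)F
F10 | step 7 | methyl (4R)-2-[bis(2,2,2-trifluoroethoxy)phosphoryl]-4-hydroxy-6-methylhept-5-enoate | COC(=O)C(C[C@@H](O)C=C(C)C)P(=O)(OCC(F)(F)F)OCC(F)(F)F
F11 | step 7 | (5R)-3-[bis(2,2,2-trifluoroethoxy)phosphoryl]-5-(2-methylprop-1-en-1-yl)oxolan-2-one | O=C1O[C@@H](C=C(C)C)CC1P(=O)(OCC(F)(F)F)OCC(F)(F)F
F12 | step 7 | (3Z,5R)-3-[(4E,8R)-8-[(tert-butyldimethylsilyl)oxy]-4,8-dimethyldeca-4,9-dien-1-ylidene]-5-(2-methylprop-1-en-1-yl)oxolan-2-one | C=C[C@](C)(O[Si](C)(C)C(C)(C)C)CC/C=C(\C)CC/C=C1/C[C@H](C=C(C)C)OC1=O
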